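**Plan**

- Retrosynthesis: cut the side-chain C4'=C5' bond (Wittig), then the C2'–CH3 bond (conjugate addition) and the C2'=C3' olefin. Join the two two-carbon arms on C3 and C5 back into one cis-alkene of a seven-membered carbocycle. Last, take O–O out from between C3 and C5 of the dioxolane.
- Forward: o-xylene → Birch diene → cyclopropane on the tetrasubstituted alkene gives meso 1,6-dimethylbicyclo[4.1.0]hept-3-ene. O2 is then inserted into its C1–C6 bond, so the three-membered ring (C1, C7, C6) grows into the 1,2-dioxolane. Ozonolysis opens the temporary carbocycle to two identical hydroxyethyl arms.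
- Enabling feature: C1–C6 is the tetra-alkyl-substituted, electron-rich edge of the cyclopropane (its σ HOMO). The cyclohexene ring fused across it forces both new C–O bonds onto one face, so the cis-3,5-dimethyl array needs no acyclic stereocontrol.
- Stereochemistry: C3/C5 relative configuration comes from the ring fusion (meso). Absolute configuration comes from lipase desymmetrisation of the meso diol. The side-chain methyl centre comes from catalyst-controlled Cu/Josiphos conjugate addition.
- Endgame: thioester → aldehyde → Wittig with the phenylhexyl ylide → diimide; the remaining arm is oxidised to the acetic acid last.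

Key step: step 4

Assumption: a first screen finds a lipase that acylates the hydroxyethyl arm on the (S)-configured ring carbon of the meso diol; alternatively, a lipase chosen for its preference for the other arm, run in the hydrolytic direction on the meso diacetate, should deliver the same monoacetate.
Assumption: of the two commercial Josiphos enantiomers, the one that delivers methyl to the Si face of C-3 of the enethioate is used.

Step 1
Reactants: 1 o-xylene
Product: 2 1,2-dimethylcyclohexa-1,4-diene
Conditions: Li, NH3(l), EtOH, Et2O, −78 → −33 °C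
Reagents that add atoms: none
Why: Birch reduction: dissolving-metal reduction of the arene leaves the two electron-donating methyl groups on one of the residual double bonds, giving the unconjugated 1,4-diene with one tetrasubstituted and one cis-disubstituted alkene; no stereocentre is formed.

Step 2
Reactants: 2 1,2-dimethylcyclohexa-1,4-diene
Product: 3 (1R,6S)-7,7-dibromo-1,6-dimethylbicyclo[4.1.0]hept-3-ene (meso)
Conditions: CHBr3, KOt-Bu, pentane, −10 → 20 °C
Reagents that add atoms: bromoform, BrC(Br)Br
Why: Dihalocarbene [2+1] cycloaddition: electrophilic singlet dibromocarbene adds concertedly and suprafacially, and much faster to the electron-rich tetrasubstituted double bond than to the disubstituted one, so the two ring-fusion centres are created cis (meso) by the mechanism.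

Step 3
Reactants: 3 (1R,6S)-7,7-dibromo-1,6-dimethylbicyclo[4.1.0]hept-3-ene
Product: 4 (1R,6S)-1,6-dimethylbicyclo[4.1.0]hept-3-ene (meso)
Conditions: Li, t-BuOH, THF, reflux
Reagents that add atoms: none
Why: Dissolving-metal hydrodehalogenation of a gem-dibromocyclopropane: both C–Br bonds are reduced through cyclopropyl radicals/anions that t-BuOH protonates, while the ring bonds, the isolated alkene and the meso ring-fusion centres stay untouched.

Step 4
Reactants: 4 (1R,6S)-1,6-dimethylbicyclo[4.1.0]hept-3-ene
Product: 5 (1R,6S)-1,6-dimethyl-7,8-dioxabicyclo[4.2.1]non-3-ene (meso)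
Conditions: O2 (1 atm), 9,10-dicyanoanthracene (5 mol %), biphenyl (0.3 equiv), Mg(ClO4)2 (0.5 equiv), MeCN, hν (405–420 nm), 0 °C
Reagents that add atoms: dioxygen, O=O
Why: Proposed new method: excited dicyanoanthracene (biphenyl as co-sensitiser) should remove one electron from the high-lying bent-bond σ orbital localised on the tetra-alkyl-substituted C1–C6 edge of the cyclopropane; the resulting radical cation with a one-electron C1···C6 bond is captured by O2/superoxide at one terminus and the peroxyl (peroxide) end then bonds to the second tertiary centre, so O–O is inserted into the three-membered ring and the cyclopropane (C1, C7, C6) becomes the 1,2-dioxolane (formal [3+2], ring enlargement 3→5). The closest known reaction types are the dicyanoanthracene-sensitised photo-oxygenation of aryl- and vinylcyclopropanes to 1,2-dioxolanes and the anodic or photo-electron-transfer 1,3-dialkoxylation of alkylcyclopropanes, which open exactly the most substituted ring bond; what is new is O2 insertion into a purely alkyl-substituted bond. The dioxolane closes by combination of the second oxygen with the C6 radical/cation centre, a five-membered closure that is transannular on the cycloheptene ring. Both new stereocentres (C1 and C6 of 5) are controlled by the carbocycle: the two carbons remain tied in the seven-membered ring, so both C–O bonds must form on the same face and the meso cis-3,5-dimethyl array should result whatever the lifetime of the open intermediate. The step needs chemoselectivity for the cyclopropane bond over the ring alkene and over deprotonation of the radical cation; the easier oxidation of a tetra-alkyl cyclopropane edge compared with a cis-dialkyl alkene, the non-nucleophilic medium, low temperature and Mg(ClO4)2 (which ties up basic superoxide) are meant to secure this.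

Step 5
Reactants: 5 (1R,6S)-1,6-dimethyl-7,8-dioxabicyclo[4.2.1]non-3-ene
Product: 7 2,2'-[(3R,5S)-3,5-dimethyl-1,2-dioxolane-3,5-diyl]di(ethan-1-ol) (meso), via dialdehyde 6 (not isolated)
Conditions: O3, pyridine (3 equiv), CH2Cl2, −78 °C; then NaBH4, MeOH, −78 → 0 °C
Reagents that add atoms: ozone, [O-][O+]=O
Why: Ozonolysis with reductive work-up: ozone cleaves the only C=C (dialkyl peroxides are inert to ozone, and pyridine lets the carbonyl oxide collapse to the dialdehyde without an added reductant) and borohydride then reduces both aldehydes without attacking the hindered di-tert-alkyl peroxide; no stereocentre is affected and the product stays meso.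

Step 6
Reactants: 7 2,2'-[(3R,5S)-3,5-dimethyl-1,2-dioxolane-3,5-diyl]di(ethan-1-ol)
Product: 8 2-[(3S,5R)-5-(2-hydroxyethyl)-3,5-dimethyl-1,2-dioxolan-3-yl]ethyl acetate
Conditions: lipase (immobilised, chosen from a panel to give 8), vinyl acetate, t-BuOMe, 25 °C
Reagents that add atoms: vinyl acetate, C=COC(C)=O
Why: Enzymatic desymmetrisation of a meso diol (lipase-catalysed irreversible transesterification with an enol ester): the chiral active site acylates only one of the two enantiotopic hydroxyethyl arms, which fixes the absolute configuration of both quaternary peroxy carbons in one operation.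

Step 7
Reactants: 8 2-[(3S,5R)-5-(2-hydroxyethyl)-3,5-dimethyl-1,2-dioxolan-3-yl]ethyl acetate
Product: 9 2-[(3S,5S)-3,5-dimethyl-5-(2-oxoethyl)-1,2-dioxolan-3-yl]ethyl acetate
Conditions: Dess–Martin periodinane, CH2Cl2, 0 °C → rt
Reagents that add atoms: none
Why: Dess–Martin oxidation: the neutral hypervalent-iodine oxidant converts the only free primary alcohol into the aldehyde without base, so the β-peroxy aldehyde is not exposed to conditions that would eliminate the peroxide; no stereocentre is touched.

Step 8
Reactants: 9 2-[(3S,5S)-3,5-dimethyl-5-(2-oxoethyl)-1,2-dioxolan-3-yl]ethyl acetate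
Product: 10 S-ethyl (2E)-4-[(3R,5S)-5-(2-acetoxyethyl)-3,5-dimethyl-1,2-dioxolan-3-yl]but-2-enethioate
Conditions: Ph3P=CHC(O)SEt, CH2Cl2, rt → 40 °C
Reagents that add atoms: S-ethyl 2-(triphenyl-λ5-phosphanylidene)ethanethioate (known stabilised ylide), CCSC(=O)C=P(c1ccccc1)(c1ccccc1)c1ccccc1
Why: Wittig olefination with a stabilised ylide: the carbonyl-stabilised phosphorane reacts under neutral conditions through reversible oxaphosphetane formation and should give the (E)-enethioate, the acceptor needed for step 9.

Step 9
Reactants: 10 S-ethyl (2E)-4-[(3R,5S)-5-(2-acetoxyethyl)-3,5-dimethyl-1,2-dioxolan-3-yl]but-2-enethioate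
Product: 11 S-ethyl (3S)-4-[(3R,5S)-5-(2-acetoxyethyl)-3,5-dimethyl-1,2-dioxolan-3-yl]-3-methylbutanethioate
Conditions: MeMgBr (1.2 equiv), CuBr·SMe2 (5 mol %), Josiphos (6 mol %, enantiomer as assumed), t-BuOMe, −75 °C; then aq NH4Cl
Reagents that add atoms: methylmagnesium bromide, C[Mg]Br
Why: Copper-catalysed asymmetric conjugate addition of a Grignard reagent to an α,β-unsaturated thioester: the chiral Cu–Josiphos complex delivers methyl to the Si face of C-3 (catalyst control, the remote ring centres have no say), which sets the future side-chain methyl centre, and at −75 °C the hindered di-tert-alkyl peroxide and the acetate should survive.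

Step 10
Reactants: 11 S-ethyl (3S)-4-[(3R,5S)-5-(2-acetoxyethyl)-3,5-dimethyl-1,2-dioxolan-3-yl]-3-methylbutanethioate
Product: 12 (3S)-4-[(3R,5S)-5-(2-hydroxyethyl)-3,5-dimethyl-1,2-dioxolan-3-yl]-3-methylbutanal
Conditions: DIBAL-H (3.3 equiv), CH2Cl2, −78 °C; then aq Rochelle salt
Reagents that add atoms: none
Why: Partial hydride reduction: at −78 °C DIBAL-H converts the thioester into the aldehyde through a stable tetrahedral aluminate and at the same time removes the acetate reductively, the methyl-bearing centre being β to the carbonyl and therefore not epimerisable.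

Step 11
Reactants: 13 (6-bromohexyl)benzene
Product: 14 (6-phenylhexyl)triphenylphosphonium bromide
Conditions: PPh3, MeCN, reflux
Reagents that add atoms: triphenylphosphine, c1ccc(cc1)P(c1ccccc1)c1ccccc1
Why: SN2 quaternisation of triphenylphosphine by the unhindered primary bromide gives the Wittig salt.

Step 12
Reactants: 14 (6-phenylhexyl)triphenylphosphonium bromide; 12 (3S)-4-[(3R,5S)-5-(2-hydroxyethyl)-3,5-dimethyl-1,2-dioxolan-3-yl]-3-methylbutanal
Product: 16 2-[(3S,5R)-3,5-dimethyl-5-[(2R,4Z)-2-methyl-10-phenyldec-4-en-1-yl]-1,2-dioxolan-3-yl]ethan-1-ol, via ylide 15 (not isolated)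
Conditions: 14 (2.3 equiv), NaHMDS (2.2 equiv), THF, −78 °C; then 12, −78 °C → rt
Reagents that add atoms: none
Why: Wittig olefination with a non-stabilised ylide: excess ylide (one equivalent is consumed as base by the free hydroxyl) joins the phenylhexyl chain to the aldehyde, mainly as the (Z)-alkene, whose geometry is irrelevant because it is reduced in the next step.

Step 13
Reactants: 16 2-[(3S,5R)-3,5-dimethyl-5-[(2R,4Z)-2-methyl-10-phenyldec-4-en-1-yl]-1,2-dioxolan-3-yl]ethan-1-ol
Product: 17 2-[(3S,5R)-3,5-dimethyl-5-[(2R)-2-methyl-10-phenyldecyl]-1,2-dioxolan-3-yl]ethan-1-ol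
Conditions: KO2C–N=N–CO2K, AcOH, MeOH/CH2Cl2, 0 °C → rt
Reagents that add atoms: none
Why: Diimide reduction: concerted syn transfer of H2 from HN=NH saturates the disubstituted alkene and, unlike catalytic hydrogenation, leaves the O–O bond and the phenyl ring intact.

Step 14
Reactants: 17 2-[(3S,5R)-3,5-dimethyl-5-[(2R)-2-methyl-10-phenyldecyl]-1,2-dioxolan-3-yl]ethan-1-ol
Product: 19 2-[(3R,5R)-3,5-dimethyl-5-[(2R)-2-methyl-10-phenyldecyl]-1,2-dioxolan-3-yl]acetic acid, via aldehyde 18 (not isolated)
Conditions: TEMPO (20 mol %), PhI(OAc)2 (2.2 equiv), MeCN/H2O (1:1), rt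
Reagents that add atoms: water, O
Why: Nitroxyl-catalysed oxidation with a hypervalent-iodine co-oxidant in aqueous acetonitrile takes the primary alcohol through the aldehyde hydrate to the carboxylic acid under near-neutral conditions that a di-tert-alkyl peroxide tolerates; no stereocentre is affected.

**Compound list**

1 | o-xylene | Cc1ccccc1C | starting material
2 | 1,2-dimethylcyclohexa-1,4-diene | CC1=C(C)CC=CC1 | intermediate
3 | (1R,6S)-7,7-dibromo-1,6-dimethylbicyclo[4.1.0]hept-3-ene (meso, cis-fused) | C1=CC[C@]2(C)C(Br)(Br)[C@]2(C)C1 | intermediate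
4 | (1R,6S)-1,6-dimethylbicyclo[4.1.0]hept-3-ene (meso, cis-fused) | C1=CC[C@]2(C)C[C@]2(C)C1 | intermediate
5 | (1R,6S)-1,6-dimethyl-7,8-dioxabicyclo[4.2.1]non-3-ene (meso) | C1=CC[C@]2(C)C[C@](C)(C1)OO2 | intermediate
6 | 2,2'-[(3R,5S)-3,5-dimethyl-1,2-dioxolane-3,5-diyl]diacetaldehyde (meso) | O=CC[C@]1(C)C[C@](C)(CC=O)OO1 | intermediate (not isolated)
7 | 2,2'-[(3R,5S)-3,5-dimethyl-1,2-dioxolane-3,5-diyl]di(ethan-1-ol) (meso) | OCC[C@]1(C)C[C@](C)(CCO)OO1 | intermediate
8 | 2-[(3S,5R)-5-(2-hydroxyethyl)-3,5-dimethyl-1,2-dioxolan-3-yl]ethyl acetate | OCC[C@]1(C)C[C@](C)(CCOC(C)=O)OO1 | intermediate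
9 | 2-[(3S,5S)-3,5-dimethyl-5-(2-oxoethyl)-1,2-dioxolan-3-yl]ethyl acetate | O=CC[C@]1(C)C[C@](C)(CCOC(C)=O)OO1 | intermediate
10 | S-ethyl (2E)-4-[(3R,5S)-5-(2-acetoxyethyl)-3,5-dimethyl-1,2-dioxolan-3-yl]but-2-enethioate | CCSC(=O)/C=C/C[C@]1(C)C[C@](C)(CCOC(C)=O)OO1 | intermediate
11 | S-ethyl (3S)-4-[(3R,5S)-5-(2-acetoxyethyl)-3,5-dimethyl-1,2-dioxolan-3-yl]-3-methylbutanethioate | CCSC(=O)C[C@@H](C)C[C@]1(C)C[C@](C)(CCOC(C)=O)OO1 | intermediate
12 | (3S)-4-[(3R,5S)-5-(2-hydroxyethyl)-3,5-dimethyl-1,2-dioxolan-3-yl]-3-methylbutanal | O=CC[C@@H](C)C[C@]1(C)C[C@](C)(CCO)OO1 | intermediate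
13 | (6-bromohexyl)benzene | BrCCCCCCc1ccccc1 | starting material
14 | (6-phenylhexyl)triphenylphosphonium bromide | [Br-].c1ccccc1CCCCCC[P+](c1ccccc1)(c1ccccc1)c1ccccc1 | intermediate
15 | (6-phenylhexylidene)triphenyl-λ5-phosphane | c1ccccc1CCCCCC=P(c1ccccc1)(c1ccccc1)c1ccccc1 | intermediate (not isolated)
16 | 2-[(3S,5R)-3,5-dimethyl-5-[(2R,4Z)-2-methyl-10-phenyldec-4-en-1-yl]-1,2-dioxolan-3-yl]ethan-1-ol | C[C@H](C/C=C\CCCCCc1ccccc1)C[C@]1(C)C[C@](C)(CCO)OO1 | intermediate
17 | 2-[(3S,5R)-3,5-dimethyl-5-[(2R)-2-methyl-10-phenyldecyl]-1,2-dioxolan-3-yl]ethan-1-ol | C[C@H](CCCCCCCCc1ccccc1)C[C@]1(C)C[C@](C)(CCO)OO1 | intermediate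
18 | 2-[(3R,5R)-3,5-dimethyl-5-[(2R)-2-methyl-10-phenyldecyl]-1,2-dioxolan-3-yl]acetaldehyde | C[C@H](CCCCCCCCc1ccccc1)C[C@]1(C)C[C@](C)(CC=O)OO1 | intermediate (not isolated)
19 | 2-[(3R,5R)-3,5-dimethyl-5-[(2R)-2-methyl-10-phenyldecyl]-1,2-dioxolan-3-yl]acetic acid | C[C@H](CCCCCCCCc1ccccc1)C[C@]1(C)C[C@](C)(CC(=O)O)OO1 | target

**Step count and risks**

Total step count: 14. Longest linear sequence: 13 (steps 1–10 and 12–14, from o-xylene).

Steps most likely to fail:

1. Step 4 (proposed new method). The radical cation may lose a proton from a neighbouring CH2 or CH3 faster than it takes up oxygen, leading to allylic or homoallylic hydroperoxides. The ring alkene may also be oxidised competitively, so that O–O insertion into the cyclopropane edge does not prevail. The fallback uses known chemistry and sets out from 4. Constant-current anodic oxidation in methanol (carbon anode, Et4NOTs), the known 1,3-dimethoxylation of alkylcyclopropanes that also opens the most substituted ring bond, should give 4,6-dimethoxy-4,6-dimethylcyclohept-1-ene F1 as a cis/trans mixture. Acid-catalysed perhydrolysis (50% H2O2, cat. H2SO4, Et2O, 0 °C), the known route from ditertiary 1,3-diol derivatives to 1,2-dioxolanes, then exchanges both tertiary methoxy groups by SN1. The second C–O bond can only form transannularly, so both isomers of F1 converge on 5, where the route is rejoined. This fallback reaches 5 in two steps without a ring enlargement.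

2. Step 6. Discrimination between the two enantiotopic arms may be poor because the stereogenic ring carbons lie β to the carbinol carbons, and over-acylation to the diacetate may compete. The fallback sets out from 7. Statistical mono-acetylation (Ac2O 1.0 equiv, pyridine, CH2Cl2) gives the racemic monoacetate. Preparative chiral-phase SFC then separates 8 from its enantiomer 2-[(3R,5S)-5-(2-hydroxyethyl)-3,5-dimethyl-1,2-dioxolan-3-yl]ethyl acetate F2. F2 is methanolysed (K2CO3, MeOH) back to meso 7 and recycled. The route is rejoined at 8.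

3. Step 9. Electron transfer from the organocopper or Grignard species to the O–O bond, 1,2-attack on the acetate, or insufficient facial selectivity next to the quaternary centre may spoil the conjugate addition. The fallback is free of copper, sets out from 9 and comes back at 12.
   - Copper-free addition of MeMgBr (1.05 equiv, THF, −78 °C) to the aldehyde gives 2-[(3S,5R)-5-(2-hydroxypropyl)-3,5-dimethyl-1,2-dioxolan-3-yl]ethyl acetate F3 (carbinol epimers).
   - Dess–Martin oxidation gives the methyl ketone 2-[(3S,5S)-3,5-dimethyl-5-(2-oxopropyl)-1,2-dioxolan-3-yl]ethyl acetate F4.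
   - Horner–Wadsworth–Emmons olefination under mild Masamune–Roush conditions ((EtO)2P(O)CH2CN, LiCl, DBU, MeCN) gives the unsaturated nitrile 2-[(3S,5R)-5-(3-cyano-2-methylprop-2-en-1-yl)-3,5-dimethyl-1,2-dioxolan-3-yl]ethyl acetate F5 (E/Z).
   - DIBAL-H at −78 °C reduces the nitrile to the enal and removes the acetate, giving 4-[(3R,5S)-5-(2-hydroxyethyl)-3,5-dimethyl-1,2-dioxolan-3-yl]-3-methylbut-2-enal F6 (E/Z).
   - Organocatalytic iminium transfer hydrogenation (chiral imidazolidinone salt, Hantzsch ester, CHCl3, −30 °C; enantioconvergent for E/Z mixtures, catalyst enantiomer chosen for the 3S product) then sets the methyl centre and delivers 12.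

Further compounds
F1 | step 4 | 4,6-dimethoxy-4,6-dimethylcyclohept-1-ene (cis/trans mixture) | COC1(C)CC=CCC(C)(OC)C1
F2 | step 6 | 2-[(3R,5S)-5-(2-hydroxyethyl)-3,5-dimethyl-1,2-dioxolan-3-yl]ethyl acetate (enantiomer of 8) | OCC[C@@]1(C)C[C@@](C)(CCOC(C)=O)OO1
F3 | step 9 | 2-[(3S,5R)-5-(2-hydroxypropyl)-3,5-dimethyl-1,2-dioxolan-3-yl]ethyl acetate (carbinol epimers) | CC(O)C[C@]1(C)C[C@](C)(CCOC(C)=O)OO1
F4 | step 9 | 2-[(3S,5S)-3,5-dimethyl-5-(2-oxopropyl)-1,2-dioxolan-3-yl]ethyl acetate | CC(=O)C[C@]1(C)C[C@](C)(CCOC(C)=O)OO1
F5 | step 9 | 2-[(3S,5R)-5-(3-cyano-2-methylprop-2-en-1-yl)-3,5-dimethyl-1,2-dioxolan-3-yl]ethyl acetate (E/Z) | N#CC=C(C)C[C@]1(C)C[C@](C)(CCOC(C)=O)OO1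
F6 | step 9 | 4-[(3R,5S)-5-(2-hydroxyethyl)-3,5-dimethyl-1,2-dioxolan-3-yl]-3-methylbut-2-enal (E/Z) | O=CC=C(C)C[C@]1(C)C[C@](C)(CCO)OO1
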